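**Abbreviations and numbering.** TBS = tert-butyldimethylsilyl, TBSO = its ether oxygen, pin = pinacolato, 9-BBN = 9-borabicyclo[3.3.1]nonane. Ring atoms are C1 (stereocentre) to C14 in the direction C1→C2→C3; C15=C16H2 is the exocyclic alkene on C1.

## Structural features

The target is a C25 monocarbocycle: a 14-membered ring (C1–C14) that carries a 6-methylhepta-1,5-dien-2-yl chain on C1 through C15. The ring holds three trisubstituted alkenes separated by CH2–CH2 pairs: C3=C4 (hydroxymethyl on C4 cis to C2, descriptor Z), C7=C8 (methyl on C8, E) and C11=C12 (methyl on C12, Z, so C10 and C13 are cis). C1 (R) is the only stereocentre; it lies between two methylene groups, has no stereogenic neighbour and is remote from the oxygen, so neither substrate relay nor a directing group can set it. The fragile elements are the five alkenes arranged as skipped 1,5-dienes (open to cationic or radical transannular reactions), the primary allylic alcohol, and the C1–H bond, which is allylic to C15=C16 and lets acid, base or metal hydrides move that alkene. The real difficulty is to close an entropically costly 14-membered ring while three alkene geometries stay fixed, one of them (Z at C11=C12) not available from common terpene feedstock, and to create an isolated tertiary stereocentre with absolute control. The key step exploits the sequence C14(sp3)–C1H–C2H2–C3(sp2) with an alkenyl carbon (C15) on C1. C1 and C2 can arrive as a vinyl group on a boron atom bound to C14; migration of C14 to C1 and bonding of C2 to C3 close the ring and leave boron on C1 for a stereoretentive alkenylation.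

## Logic of the disconnections

**26 to 25.** The O–Si bond is cut. The allylic hydroxyl must be masked against organolithium reagents, ylide and borane; the skeleton is unchanged. The forward step must cleave a silyl ether without touching five alkenes, which fluoride does.

**25 to 20 and 23 (from 22, from 21).** The C1–C15 bond is cut. This is an sp3–sp2 bond at the stereocentre, and a boron-to-carbon 1,2-migration forms it with retention. The cut removes eight carbons and two alkenes and leaves a secondary boronate. The forward step needs complete borate formation at a hindered secondary boronate, and iodine must attack only the borate alkene.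

**20 to 16 and 18 (from 17).** The C1–C14 and C2–C3 bonds are cut. This turns ring plus stereocentre into an achiral open chain whose three alkenes are already fixed, with a two-carbon linchpin. The forward step must select one enantiotopic face of the vinyl group by catalyst control, close the ring faster than chains oligomerise, scavenge halide, and retain geometry at C3. Bromine (not iodine) is kept on C3 of 16 because it must survive the assembly of 16.

**16 to 9 and 14.** The C10–C11 bond (sp3–sp2) is cut. Boron and bromine then sit on different fragments until the step before cyclisation, and the Z geometry of C11=C12 comes from an alkenyl iodide of fixed geometry. A join of C9 to C10 through a sulfone was set aside: the allylic sulfone would later have to be removed with a palladium catalyst and a hydride source, which would also reduce the C3–Br bond. The forward step must distinguish C–I from C–Br in oxidative addition, keep the primary pinacol boronate out of transmetalation, and hydroborate only the terminal alkene of a diene.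

**14 to 12 and 13; 12 to 11; 11 to 2.** The C13–C14 bond is cut (alkylation of a boron-stabilised carbanion), then C–Br is exchanged for C–O, then C12–CH3 and C11–I are cut (carbometalation of 2 with MeMgBr, then iodine). The boronate is introduced by a polar process because a C14 radical would be homoallylic to C11=C12 and could scramble its geometry through a cyclopropylcarbinyl radical. The fragment comes in three steps from a three-carbon feedstock. The forward steps need SN2 (not SN2′) alkylation and anti addition across the alkyne.

**9 to 8, 7, 6, 5, then 1 and 2.** The cuts are C9=C10 (methylenation), C9–O (allylic oxidation), O–Si, and finally C4–C5 with C3–Br (carbomagnesiation and bromination). Anti addition fixes Z at C3=C4. The Grignard reagent 3 is the simplest possible, so the excess this reaction consumes is cheap. The E geometry at C7=C8 comes from oxidising the methyl group trans to the chain of a prenyl terminus. The forward steps need an oxidation that selects the electron-rich alkene over the bromoalkene.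

**22 to 21.** The C=N bond is cut; 21 is commercial, and the hydrazone is the precursor of 23.

## Other disconnections considered

**Alternative 1:** The cut is the C3=C4 double bond. In the forward sense the C4 carbanion of the open-chain bis(2,2,2-trifluoroethyl) phosphonoester A1 (aldehyde at C3, C1 already R and carrying the side chain) would be formed with KN(SiMe3)2 and 18-crown-6 at high dilution. It would condense with the aldehyde to give the macrocyclic enoate A2 with the ester cis to C2, and iBu2AlH would then give 26.
- In its favour: olefination macrocyclisations are established for rings of this size. The ester is the oxygen function in latent form, so no protecting group is needed and one step follows ring closure. On this count it is better than the chosen plan, which needs two steps after cyclisation. C1 is β to the aldehyde and cannot epimerise.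
- Against it: nothing in the key step creates C1. A separate enantioselective operation must place the stereocentre and the whole side chain in a long chain that finally carries an enolisable aldehyde and an acidic phosphonate together. The cis selectivity of trifluoroethyl phosphonates is kinetic, and in a 14-membered closure it competes with conformational preferences of the ring. The geometry of the most functionalised alkene would therefore be decided in the least predictable step, whereas the chosen plan fixes C3=C4 before the ring is closed.
- Comparison: both close the ring at C3. Alternative 1 uses polar chemistry with precedent and needs no new method, which is an advantage. The chosen plan forms two C–C bonds and the stereocentre in the ring-closing event and is likely shorter overall.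

**Alternative 2:** The cut is C1–C14, read through a [3,3] retron (C15=C16 next to C1, carboxyl on C14). The 18-membered allylic macrolactone A3 would be converted into its boron enolate with a chiral 2-bromo-1,3,2-diazaborolidine and Et3N. Rearrangement would give the acid A4, contracted to the 14-membered carbocycle. Removal of the carboxyl group and of the silyl group would lead to 26.
- In its favour: ring formation is delegated to a macrolactonisation, and the C–C bond then forms inside a ring without a dilution demand. C1, the exocyclic alkene and the side chain appear together, so no separate alkenylation at C1 is needed. On this point it is better than the chosen plan.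
- Against it: A4 carries a carboxyl group and a second stereocentre at C14 that the target lacks. Removing the carboxyl group would need a radical decarboxylation in which the C14 radical is homoallylic to both C11=C12 and C15=C16 and faces transannular alkenes, so cyclisation or loss of alkene geometry threatens. A3 needs a geometrically pure trisubstituted C1=C15 alkene (drawn E here). The enolate geometry is imposed by the ring, so the face selectivity of the boron reagent is as uncertain as the induction in the chosen key step.
- Comparison: at least three steps follow the key step instead of two, and a seco-acid with four defined alkenes precedes it.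

**Alternative 3:** The cut is C9–C10. The C9 carbanion of the (E)-allylic phenyl sulfone A5, formed with KN(SiMe3)2 at high dilution, would displace the (Z)-allylic bromide at C10 and give the macrocyclic sulfone A6 as a C9 epimer mixture. Reductive desulfonylation would give 25, and desilylation 26.
- In its favour: alkylation of sulfone-stabilised allyl anions by allylic halides is a long-proven route to macrocyclic terpenoids. All three ring alkenes and C1 are in place before closure, so the cyclisation decides no stereochemistry. On the reliability of the ring-closing event it is better than the chosen plan. On control of alkene geometry the two are equal.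
- Against it: C1 and the side chain must be built in the open chain by a separate enantioselective step. The sulfone costs two extra operations. Its reductive removal next to C7=C8 can shift or isomerise that alkene. A5 combines an acidic sulfone with a labile allylic bromide and would have to be made just before use.
- Comparison: the route would be roughly four steps longer than the chosen plan.

Key step: step 10

**Assumption.** The ligand is written as the (Rp,Rp) enantiomer of MandyPhos. Which enantiomer leads to (R)-20 in the tethered case cannot be derived with certainty from the open-chain reaction, and the mirror-image ligand is the immediate remedy if the other face is preferred.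

**Remark on the structures.** The geometries and descriptors were checked (Z bromoalkene in 16; 3Z, 7E, 11Z in 20 and 26; R at C1 in 20, 25 and 26, with retention in step 12). They are mutually consistent, so no structure was corrected.

## Steps

Step 1
Reactants: 1 5-bromo-2-methylpent-2-ene; 2 prop-2-yn-1-ol
Product: 5 (2Z)-2-(bromomethylidene)-6-methylhept-5-en-1-ol, via (4-methylpent-3-en-1-yl)magnesium bromide 3 (not isolated), via C3-magnesiated homoprenyl allyl alkoxide 4 (not isolated)
Conditions: 1, Mg, THF, rt; then 2 (0.4 equiv), CuI (10 mol%), Et2O–THF, −10 °C → rt; then BrCl2C–CCl2Br, −40 → 0 °C; aq. NH4Cl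
Reagents that add atoms: 1,2-dibromo-1,1,2,2-tetrachloroethane, BrC(Cl)(Cl)C(Cl)(Cl)Br
Why: Copper-catalysed carbomagnesiation of the magnesium alkoxide of 2: the alkoxide directs anti addition, the alkyl group goes to the internal carbon (C4) and magnesium to the terminal carbon (C3), held cis to CH2O in a five-membered chelate, and bromination of the C–Mg bond with retention should give the Z bromoalkene. Bromine and not iodine is placed on C3 so that this bond stays intact in step 9, and the excess of Grignard reagent that the reaction needs is the cheap reagent 3.

Step 2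
Reactants: 5 (2Z)-2-(bromomethylidene)-6-methylhept-5-en-1-ol
Product: 6 {[(2Z)-2-(bromomethylidene)-6-methylhept-5-en-1-yl]oxy}(tert-butyl)dimethylsilane
Conditions: TBSCl, imidazole, CH2Cl2, 0 °C → rt
Reagents that add atoms: tert-butyl(chloro)dimethylsilane, CC(C)(C)[Si](C)(C)Cl
Why: Standard silylation of a primary allylic alcohol; the silyl ether is inert to SeO2, ylide, borane, aqueous carbonate and organolithium reagents at low temperature.

Step 3
Reactants: 6 {[(2Z)-2-(bromomethylidene)-6-methylhept-5-en-1-yl]oxy}(tert-butyl)dimethylsilane
Product: 7 (2E,6Z)-7-bromo-6-(TBSO-methyl)-2-methylhepta-2,6-dien-1-ol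
Conditions: SeO2 (0.3 equiv), t-BuOOH (3 equiv), salicylic acid (0.1 equiv), CH2Cl2, rt
Reagents that add atoms: tert-butyl hydroperoxide, CC(C)(C)OO; selenium dioxide (oxygen carrier), O=[Se]=O
Why: Allylic oxidation by SeO2 (ene reaction, then [2,3]-sigmatropic shift) should occur at the electron-rich trisubstituted alkene and, at a gem-dimethyl terminus, at the methyl group trans to the chain, which gives the E allylic alcohol (C9–OH); the bromoalkene is deactivated. Any 8 formed by over-oxidation is carried into step 4.

Step 4
Reactants: 7 (2E,6Z)-7-bromo-6-(TBSO-methyl)-2-methylhepta-2,6-dien-1-ol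
Product: 8 (2E,6Z)-7-bromo-6-(TBSO-methyl)-2-methylhepta-2,6-dienal
Conditions: MnO2, CH2Cl2, rt
Reagents that add atoms: none
Why: MnO2 oxidises only the allylic alcohol and converges alcohol and over-oxidised material on the E enal without touching the silyl ether or the bromoalkene.

Step 5
Reactants: 8 (2E,6Z)-7-bromo-6-(TBSO-methyl)-2-methylhepta-2,6-dienal
Product: 9 (1Z,5E)-1-bromo-2-(TBSO-methyl)-6-methylocta-1,5,7-triene
Conditions: Ph3PCH3Br, KOtBu, THF, 0 °C; then 8, −78 → 0 °C
Reagents that add atoms: methyltriphenylphosphonium bromide, C[P+](c1ccccc1)(c1ccccc1)c1ccccc1.[Br-]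
Why: Wittig methylenation of the enal by 1,2-addition should give the terminal diene (C9=C10); the ylide is preformed so that no free base meets the bromoalkene, and the C7=C8 geometry is not affected.

Step 6
Reactants: 2 prop-2-yn-1-ol
Product: 11 (2Z)-3-iodo-2-methylprop-2-en-1-ol, via C3-magnesiated methallyl alkoxide 10 (not isolated)
Conditions: MeMgBr (3 equiv), CuI (10 mol%), Et2O, −10 °C → rt; then I2, −40 → 0 °C
Reagents that add atoms: methylmagnesium bromide, C[Mg]Br; iodine, II
Why: The same copper-catalysed anti-carbomagnesiation as in step 1, now with MeMgBr: methyl adds to the internal carbon (C12), magnesium to the terminal carbon (C11) cis to CH2O, and iodinolysis with retention should give the Z iodoalkene in which iodine is cis to the carbon that becomes C13.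

Step 7
Reactants: 11 (2Z)-3-iodo-2-methylprop-2-en-1-ol
Product: 12 (1Z)-3-bromo-1-iodo-2-methylprop-1-ene
Conditions: CBr4, PPh3, CH2Cl2, 0 °C
Reagents that add atoms: tetrabromomethane, BrC(Br)(Br)Br
Why: Appel bromination of a primary allylic alcohol under neutral conditions; substitution at the oxygen-activated carbon, with no allylic shift expected because the other allyl terminus carries iodine.

Step 8
Reactants: 12 (1Z)-3-bromo-1-iodo-2-methylprop-1-ene; 13 bis(4,4,5,5-tetramethyl-1,3,2-dioxaborolan-2-yl)methane
Product: 14 2-[(3Z)-4-iodo-3-methylbut-3-en-1-yl]-4,4,5,5-tetramethyl-1,3,2-dioxaborolane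
Conditions: 13 (1.3 equiv), NaOtBu, THF, rt; then 12, 0 °C → rt
Reagents that add atoms: none
Why: Alkoxide-promoted deborylative alkylation: NaOtBu adds to one boron of 13 and releases a boron-stabilised carbanion that displaces the primary allylic bromide by SN2, forming C13–C14 with the pinacol boronate in place. The process is polar, so no C14 radical appears that could scramble the Z alkene, and the alkenyl iodide is untouched.

Step 9
Reactants: 9 (1Z,5E)-1-bromo-2-(TBSO-methyl)-6-methylocta-1,5,7-triene; 14 2-[(3Z)-4-iodo-3-methylbut-3-en-1-yl]-4,4,5,5-tetramethyl-1,3,2-dioxaborolane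
Product: 16 2-[(3Z,7E,11Z)-12-bromo-11-(TBSO-methyl)-3,7-dimethyldodeca-3,7,11-trien-1-yl]-4,4,5,5-tetramethyl-1,3,2-dioxaborolane, via B-alkyl-9-BBN 15 (not isolated)
Conditions: 9, 9-BBN, THF, 0 °C → rt; then 14, Pd(dppf)Cl2 (5 mol%), AsPh3, Cs2CO3, DMF–H2O, rt
Reagents that add atoms: none
Why: 9-BBN should add to the monosubstituted terminus of the diene with boron on C10 (the trisubstituted alkenes and the bromoalkene are too hindered), and B-alkyl Suzuki–Miyaura coupling with the alkenyl iodide forms C10–C11 with retention of the Z geometry. Oxidative addition selects C–I over the hindered C–Br at room temperature, and a primary pinacol boronate does not transmetalate under these mild conditions, so both cyclisation handles survive.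

Step 10
Reactants: 16 2-[(3Z,7E,11Z)-12-bromo-11-(TBSO-methyl)-3,7-dimethyldodeca-3,7,11-trien-1-yl]-4,4,5,5-tetramethyl-1,3,2-dioxaborolane; 17 tetraethenylstannane
Product: 20 2-[(1R,3Z,7E,11Z)-4-(TBSO-methyl)-8,12-dimethylcyclotetradeca-3,7,11-trien-1-yl]-4,4,5,5-tetramethyl-1,3,2-dioxaborolane, via vinyllithium 18 (not isolated), via lithium vinylborate 19 (not isolated)
Conditions: 17 (0.27 equiv), n-BuLi, pentane, rt, precipitated 18 washed and taken up in THF; 16, THF, −78 °C → rt; then syringe-pump addition to Pd(OAc)2 (10 mol%), (Rp,Rp)-MandyPhos (12 mol%), NaOTf (3 equiv), THF, 60 °C, final concentration about 0.002 M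
Reagents that add atoms: none
Why: Proposed new method: the closest known reaction type is the intermolecular, enantioselective conjunctive cross-coupling of vinylboron ate complexes with alkenyl or aryl electrophiles under Pd(OAc)2 and MandyPhos, here asked to operate between the two ends of one chain. Zerovalent palladium should insert into the C3–Br bond with retention, and NaOTf removes bromide as NaBr so that a cationic divalent alkenylpalladium is free to bind the electron-rich vinyl group of borate 19 at the other terminus. Coordination triggers the 1,2-metallate shift: C14 moves from boron to C1 anti to palladium while palladium bonds to C2, which gives a 15-membered palladacycle; reductive elimination then joins C2 to C3, closes the 14-membered carbocycle in an end-to-end mode and returns zerovalent palladium. C1 is the only new stereocentre and is set by catalyst control: the chiral bisphosphine decides which enantiotopic face of the vinyl borate palladium takes, and the anti migration translates this into (R). The step needs ring closure to outrun oligomerisation (slow addition into a dilute, warm catalyst solution; a chain already bent by three trisubstituted alkenes), metallate shift to outrun direct vinyl transfer to C3 (cationic palladium, wide bite angle, halide scavenging) and reductive elimination to outrun β-hydride loss from C1. Within the substrate the primary alkyl C14 is a good migrating group, the pinacol oxygens do not migrate, C3–Br is the only carbon–halogen bond, and the vinyl borate is by far the most nucleophilic alkene, so the three chain alkenes stay out of the reaction. Borate formation at −78 °C is faster than bromine–lithium exchange, which is why 18 can be added to a molecule that carries the bromoalkene.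

Step 11
Reactants: 21 6-methylhept-5-en-2-one
Product: 22 N′-[(2E)-6-methylhept-5-en-2-ylidene]-2,4,6-tri(propan-2-yl)benzenesulfonohydrazide
Conditions: 2,4,6-triisopropylbenzenesulfonohydrazide, MeOH, cat. HCl, rt
Reagents that add atoms: 2,4,6-tri(propan-2-yl)benzenesulfonohydrazide, CC(C)c1cc(C(C)C)c(S(=O)(=O)NN)c(C(C)C)c1
Why: Condensation of the methyl ketone with the hindered sulfonyl hydrazide gives the hydrazone (E isomer expected); the triisopropylphenyl group blocks ortho-lithiation in the next step.

Step 12
Reactants: 20 2-[(1R,3Z,7E,11Z)-4-(TBSO-methyl)-8,12-dimethylcyclotetradeca-3,7,11-trien-1-yl]-4,4,5,5-tetramethyl-1,3,2-dioxaborolane; 22 N′-[(2E)-6-methylhept-5-en-2-ylidene]-2,4,6-tri(propan-2-yl)benzenesulfonohydrazide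
Product: 25 tert-butyl{[(1Z,4R,7Z,11E)-7,11-dimethyl-4-(6-methylhepta-1,5-dien-2-yl)cyclotetradeca-1,7,11-trien-1-yl]methoxy}dimethylsilane, via 2-lithio-6-methylhepta-1,5-diene 23 (not isolated), via lithium alkenylborate 24 (not isolated)
Conditions: 22 (1.5 equiv), n-BuLi (2.0 equiv per 22), THF, −78 → 0 °C; 20, THF, −78 °C; I2, THF, then NaOMe, MeOH, −78 °C → rt
Reagents that add atoms: none
Why: Shapiro reaction: double deprotonation (N–H, then the methyl group syn to nitrogen) and loss of sulfinate and N2 give the 2-lithio-1-alkene 23, which adds to boron of 20. In the Zweifel olefination iodine activates the alkenyl group of 24, C1 migrates from boron to C15 with retention, and NaOMe induces anti elimination of boron and iodine to form C15=C16; C1 keeps its (R) configuration because it is the migrating carbon.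

Step 13
Reactants: 25 tert-butyl{[(1Z,4R,7Z,11E)-7,11-dimethyl-4-(6-methylhepta-1,5-dien-2-yl)cyclotetradeca-1,7,11-trien-1-yl]methoxy}dimethylsilane
Product: 26 [(1Z,4R,7Z,11E)-7,11-dimethyl-4-(6-methylhepta-1,5-dien-2-yl)cyclotetradeca-1,7,11-trien-1-yl]methanol
Conditions: Bu4NF, THF, 0 °C → rt
Reagents that add atoms: none
Why: Fluoride cleaves the primary silyl ether under conditions that leave the five alkenes and the allylic C1–H untouched; no stereocentre is involved.

## Compound list

1 | 5-bromo-2-methylpent-2-ene | CC(C)=CCCBr | starting material
2 | prop-2-yn-1-ol (propargyl alcohol) | C#CCO | starting material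
3 | (4-methylpent-3-en-1-yl)magnesium bromide | CC(C)=CCC[Mg]Br | intermediate
4 | bromomagnesium alkoxide of (Z)-2-[(bromomagnesio)methylidene]-6-methylhept-5-en-1-ol (Mg cis to CH2O) | Br[Mg]/C=C(\CO[Mg]Br)CCC=C(C)C | intermediate
5 | (2Z)-2-(bromomethylidene)-6-methylhept-5-en-1-ol (Br cis to CH2OH) | Br/C=C(\CO)CCC=C(C)C | intermediate
6 | {[(2Z)-2-(bromomethylidene)-6-methylhept-5-en-1-yl]oxy}(tert-butyl)dimethylsilane | Br/C=C(\CO[Si](C)(C)C(C)(C)C)CCC=C(C)C | intermediate
7 | (2E,6Z)-7-bromo-6-{[(tert-butyldimethylsilyl)oxy]methyl}-2-methylhepta-2,6-dien-1-ol | Br/C=C(\CO[Si](C)(C)C(C)(C)C)CC/C=C(\C)CO | intermediate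
8 | (2E,6Z)-7-bromo-6-{[(tert-butyldimethylsilyl)oxy]methyl}-2-methylhepta-2,6-dienal | Br/C=C(\CO[Si](C)(C)C(C)(C)C)CC/C=C(\C)C=O | intermediate
9 | (1Z,5E)-1-bromo-2-{[(tert-butyldimethylsilyl)oxy]methyl}-6-methylocta-1,5,7-triene | Br/C=C(\CO[Si](C)(C)C(C)(C)C)CC/C=C(\C)C=C | intermediate
10 | bromomagnesium alkoxide of (Z)-3-(bromomagnesio)-2-methylprop-2-en-1-ol (Mg cis to CH2O) | Br[Mg]/C=C(\CO[Mg]Br)C | intermediate
11 | (2Z)-3-iodo-2-methylprop-2-en-1-ol | I/C=C(/C)CO | intermediate
12 | (1Z)-3-bromo-1-iodo-2-methylprop-1-ene | I/C=C(/C)CBr | intermediate
13 | bis(4,4,5,5-tetramethyl-1,3,2-dioxaborolan-2-yl)methane | CC1(C)OB(CB2OC(C)(C)C(C)(C)O2)OC1(C)C | starting material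
14 | 2-[(3Z)-4-iodo-3-methylbut-3-en-1-yl]-4,4,5,5-tetramethyl-1,3,2-dioxaborolane | I/C=C(/C)CCB1OC(C)(C)C(C)(C)O1 | intermediate
15 | 9-[(3E,7Z)-8-bromo-7-{[(tert-butyldimethylsilyl)oxy]methyl}-3-methylocta-3,7-dien-1-yl]-9-borabicyclo[3.3.1]nonane | Br/C=C(\CO[Si](C)(C)C(C)(C)C)CC/C=C(\C)CCB1C2CCCC1CCC2 | intermediate
16 | 2-[(3Z,7E,11Z)-12-bromo-11-{[(tert-butyldimethylsilyl)oxy]methyl}-3,7-dimethyldodeca-3,7,11-trien-1-yl]-4,4,5,5-tetramethyl-1,3,2-dioxaborolane (cyclisation precursor) | Br/C=C(\CO[Si](C)(C)C(C)(C)C)CC/C=C(\C)CC/C=C(/C)CCB1OC(C)(C)C(C)(C)O1 | intermediate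
17 | tetraethenylstannane (tetravinyltin) | C=C[Sn](C=C)(C=C)C=C | starting material
18 | vinyllithium | C=C[Li] | intermediate
19 | lithium ethenyl(pinacolato)borate of 16 (four-coordinate boron on C14) | [Li+].Br/C=C(\CO[Si](C)(C)C(C)(C)C)CC/C=C(\C)CC/C=C(/C)CC[B-]1(C=C)OC(C)(C)C(C)(C)O1 | intermediate
20 | 2-[(1R,3Z,7E,11Z)-4-{[(tert-butyldimethylsilyl)oxy]methyl}-8,12-dimethylcyclotetradeca-3,7,11-trien-1-yl]-4,4,5,5-tetramethyl-1,3,2-dioxaborolane | CC1(C)OB(OC1(C)C)[C@H]2C/C=C(\CO[Si](C)(C)C(C)(C)C)CC/C=C(\C)CC/C=C(/C)CC2 | intermediate
21 | 6-methylhept-5-en-2-one | CC(=O)CCC=C(C)C | starting material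
22 | N′-[(2E)-6-methylhept-5-en-2-ylidene]-2,4,6-tri(propan-2-yl)benzenesulfonohydrazide | C/C(CCC=C(C)C)=N\NS(=O)(=O)c1c(C(C)C)cc(C(C)C)cc1C(C)C | intermediate
23 | 2-lithio-6-methylhepta-1,5-diene | [Li]C(=C)CCC=C(C)C | intermediate
24 | lithium (6-methylhepta-1,5-dien-2-yl)(pinacolato)borate of 20 (C1 R) | [Li+].CC1(C)O[B-](OC1(C)C)(C(=C)CCC=C(C)C)[C@H]2C/C=C(\CO[Si](C)(C)C(C)(C)C)CC/C=C(\C)CC/C=C(/C)CC2 | intermediate
25 | tert-butyl{[(1Z,4R,7Z,11E)-7,11-dimethyl-4-(6-methylhepta-1,5-dien-2-yl)cyclotetradeca-1,7,11-trien-1-yl]methoxy}dimethylsilane (in the ring numbering used here 1R,3Z,7E,11Z) | C=C(CCC=C(C)C)[C@H]1C/C=C(\CO[Si](C)(C)C(C)(C)C)CC/C=C(\C)CC/C=C(/C)CC1 | intermediate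
26 | [(1Z,4R,7Z,11E)-7,11-dimethyl-4-(6-methylhepta-1,5-dien-2-yl)cyclotetradeca-1,7,11-trien-1-yl]methanol (in the ring numbering used here 1R,3Z,7E,11Z) | C=C(CCC=C(C)C)[C@H]1C/C=C(\CO)CC/C=C(\C)CC/C=C(/C)CC1 | target

## Step count and least certain steps

Total step count: 13. Longest linear sequence: 9 steps (steps 1, 2, 3, 4, 5, 9, 10, 12, 13).

**Step 10 (key step, new method).** Several processes may compete with the intended closure.
- Chain-to-chain coupling may outrun ring closure, because the alkenylpalladium end must find the vinyl borate of its own chain.
- Direct transfer of the vinyl group to C3, or β-hydride loss after the metallate shift, may take over if bromide is not fully removed from palladium.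
- The enantiofacial selection that the ligand exerts in open-chain cases may be weakened or reversed by the conformational demands of the forming macrocycle.

The diol on boron, the addition rate and the ligand enantiomer are the variables to adjust first. The fallback uses only known reaction types and closes the ring at C10–C11; it sets out from 2, 13 and 9 and returns at 20.
- Carbomagnesiation of 2 as in step 6 and quenching of 10 with N-chlorosuccinimide would give (2Z)-3-chloro-2-methylprop-2-en-1-ol F1.
- Appel bromination would give (1Z)-3-bromo-1-chloro-2-methylprop-1-ene F2, and alkylation of 13 as in step 8 would give the chloroalkenyl pinacol boronate F3.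
- With 18 this forms the lithium vinylborate F4. It would be coupled with bromide 9 under the established intermolecular conditions (Pd(OAc)2, MandyPhos, NaOTf, THF, 60 °C; the alkenyl chloride does not react) to give the open-chain (R) secondary boronate F5.
- Hydroboration of its diene terminus with 9-BBN would give the borane F6. Intramolecular B-alkyl Suzuki–Miyaura coupling at the alkenyl chloride (Pd(OAc)2, SPhos, K3PO4, THF–H2O, high dilution) would close the ring and give 20.

**Step 9.** Three processes may interfere: oxidative addition at the bromoalkene of 9 or 16 (leading to oligomers), incomplete regioselectivity in the hydroboration of the diene, and base-mediated loss of the pinacol boronate. The fallback separates the two events and couples without base; it sets out from 9 and returns at 16. Hydroboration of 9 with 9-BBN and oxidation with NaBO3 would give the primary alcohol F7, which can be purified from regioisomers. I2, PPh3 and imidazole would give the iodide F8. Zinc insertion (Zn, LiCl, THF) would give the alkylzinc iodide F9, which the alkenyl bromide tolerates. Negishi coupling with 14 (Pd(PPh3)4, THF, rt) would give 16.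

**Step 12.** Borate formation between the branched alkenyllithium 23 and the hindered secondary boronate may be incomplete. The sulfinate released in the Shapiro reaction may consume iodine, and an excess of iodine may then attack the trisubstituted alkenes. The fallback builds the side chain in stages; it sets out from 20 and returns at 25. Addition of 1-ethoxyvinyllithium (from ethyl vinyl ether and t-BuLi), then I2 and NaOMe, would give the enol ether F10, and mild aqueous acid would give the methyl ketone F11 with retention at C1. Kinetic deprotonation of the methyl group (LiN(iPr)2, THF, −78 °C) and alkylation with 1-bromo-3-methylbut-2-ene would give the ketone F12. Methylenation with salt-free Ph3P=CH2 or with Cp2TiMe2, chosen to avoid epimerisation at C1, would give 25.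

**Step 3.** The allylic oxidation may stop early, over-oxidise, or attack the allylic positions next to the bromoalkene. The fallback builds the E enal by olefination; it sets out from 6 and returns at 8. Ozonolysis of the electron-rich alkene of 6 (O3, CH2Cl2–pyridine, −78 °C, then PPh3; the bromoalkene reacts far more slowly) would give the aldehyde F13. Wittig reaction with the stabilised ylide Ph3P=C(CH3)CHO (toluene, 80 °C) would give 8 with E geometry.

## Further compounds

F1 | step 10 | (2Z)-3-chloro-2-methylprop-2-en-1-ol | Cl/C=C(/C)CO
F2 | step 10 | (1Z)-3-bromo-1-chloro-2-methylprop-1-ene | Cl/C=C(/C)CBr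
F3 | step 10 | 2-[(3Z)-4-chloro-3-methylbut-3-en-1-yl]-4,4,5,5-tetramethyl-1,3,2-dioxaborolane | Cl/C=C(/C)CCB1OC(C)(C)C(C)(C)O1
F4 | step 10 | lithium ethenyl(pinacolato)borate of F3 | [Li+].Cl/C=C(/C)CC[B-]1(C=C)OC(C)(C)C(C)(C)O1
F5 | step 10 | 2-[(1Z,5R,7Z,11E)-8-{[(tert-butyldimethylsilyl)oxy]methyl}-1-chloro-2,12-dimethyltetradeca-1,7,11,13-tetraen-5-yl]-4,4,5,5-tetramethyl-1,3,2-dioxaborolane | Cl/C=C(/C)CC[C@@H](B1OC(C)(C)C(C)(C)O1)C/C=C(\CO[Si](C)(C)C(C)(C)C)CC/C=C(\C)C=C
F6 | step 10 | 9-BBN adduct of F5 at the terminal carbon of the diene | Cl/C=C(/C)CC[C@@H](B1OC(C)(C)C(C)(C)O1)C/C=C(\CO[Si](C)(C)C(C)(C)C)CC/C=C(\C)CCB1C2CCCC1CCC2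
F7 | step 9 | (3E,7Z)-8-bromo-7-{[(tert-butyldimethylsilyl)oxy]methyl}-3-methylocta-3,7-dien-1-ol | Br/C=C(\CO[Si](C)(C)C(C)(C)C)CC/C=C(\C)CCO
F8 | step 9 | (1Z,5E)-1-bromo-2-{[(tert-butyldimethylsilyl)oxy]methyl}-8-iodo-6-methylocta-1,5-diene | Br/C=C(\CO[Si](C)(C)C(C)(C)C)CC/C=C(\C)CCI
F9 | step 9 | [(3E,7Z)-8-bromo-7-{[(tert-butyldimethylsilyl)oxy]methyl}-3-methylocta-3,7-dien-1-yl]zinc iodide | Br/C=C(\CO[Si](C)(C)C(C)(C)C)CC/C=C(\C)CC[Zn]I
F10 | step 12 | tert-butyl{[(1Z,4R,7Z,11E)-4-(1-ethoxyethenyl)-7,11-dimethylcyclotetradeca-1,7,11-trien-1-yl]methoxy}dimethylsilane | C=C(OCC)[C@H]1C/C=C(\CO[Si](C)(C)C(C)(C)C)CC/C=C(\C)CC/C=C(/C)CC1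
F11 | step 12 | 1-[(1R,3Z,7E,11Z)-4-{[(tert-butyldimethylsilyl)oxy]methyl}-8,12-dimethylcyclotetradeca-3,7,11-trien-1-yl]ethan-1-one | CC(=O)[C@H]1C/C=C(\CO[Si](C)(C)C(C)(C)C)CC/C=C(\C)CC/C=C(/C)CC1
F12 | step 12 | 1-[(1R,3Z,7E,11Z)-4-{[(tert-butyldimethylsilyl)oxy]methyl}-8,12-dimethylcyclotetradeca-3,7,11-trien-1-yl]-5-methylhex-4-en-1-one | CC(C)=CCCC(=O)[C@H]1C/C=C(\CO[Si](C)(C)C(C)(C)C)CC/C=C(\C)CC/C=C(/C)CC1
F13 | step 3 | (4Z)-5-bromo-4-{[(tert-butyldimethylsilyl)oxy]methyl}pent-4-enal | Br/C=C(\CO[Si](C)(C)C(C)(C)C)CCC=O
A1 | alternative 1 | open-chain C3 aldehyde with bis(2,2,2-trifluoroethyl) phosphonoester at C4, C1 (R) carrying the side chain | O=CC[C@H](C(=C)CCC=C(C)C)CC/C(C)=C\CC/C(C)=C/CCC(C(=O)OC)P(=O)(OCC(F)(F)F)OCC(F)(F)F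
A2 | alternative 1 | 14-membered carbocyclic (Z)-enoate, methyl ester on C4 | C=C(CCC=C(C)C)[C@H]1C/C=C(\C(=O)OC)CC/C=C(\C)CC/C=C(/C)CC1
A3 | alternative 2 | 18-membered allylic macrolactone (carbonyl on C14, ester oxygen on C16, C1=C15 drawn E), TBDPS ether | O=C1CC/C(C)=C\CC/C(C)=C/CC/C(CO[Si](c2ccccc2)(c2ccccc2)C(C)(C)C)=C/C/C=C(\CCC=C(C)C)CO1
A4 | alternative 2 | 14-membered carbocyclic acid with carboxyl on C14, TBDPS ether | C=C(CCC=C(C)C)[C@H]1C/C=C(\CO[Si](c2ccccc2)(c2ccccc2)C(C)(C)C)CC/C=C(\C)CC/C=C(/C)C[C@@H]1C(=O)O
A5 | alternative 3 | open-chain (E)-allylic phenyl sulfone at C9 with (Z)-allylic bromide at C10, C1 (R), TBS ether | BrC/C=C(/C)CC[C@@H](C(=C)CCC=C(C)C)C/C=C(\CO[Si](C)(C)C(C)(C)C)CC/C=C(\C)CS(=O)(=O)c1ccccc1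
A6 | alternative 3 | 14-membered carbocycle with phenylsulfonyl group on C9 (C9 epimer mixture), TBS ether | C=C(CCC=C(C)C)[C@H]1C/C=C(\CO[Si](C)(C)C(C)(C)C)CC/C=C(\C)C(S(=O)(=O)c2ccccc2)C/C=C(/C)CC1
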